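in all of them: starting material 0.40 M; gas phase 30 mM (held)

|  | protic impurity | free catalyst | remark | time |
|---|---|---|---|---|
| autumn | 8 mM | 0.80 mM | the very flask that is asked about, followed so far |  |
| midnight | 8 mM | 1.6 mM | run made earlier |  |
| flask | 8.00 mM | 0.80 mM |  | 2.0 min |

| autumn: time / s | autumn: target / % | midnight: time / s | midnight: target / % |
|---|---|---|---|
| 12.0 | 8.1 | 10.0 | 10.6 |
| 25.0 | 12.7 | 12.0 | 11.8 |
| 40.0 | 15.1 | 25.0 | 18.0 |
| 50.0 | 15.6 | 40.0 | 20.4 |
| 60.0 | 16.0 | 80.0 | 20.5 |

(each reading ± 0.3 percentage points)

* the target standing at 2.0 min, as a percentage of the starting material charged
* the change that raises the amount of target at 2.0 min, in percent of the starting material charged most ("none" if none brings more than 2 percentage points) (red / blue / violet / none)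
* amount of target at 2.0 min, in percent of the starting material charged, after violet

- red: doubling the amount of free catalyst, all else as stated
- blue: doubling the transfer coefficient of the gas phase, all else as stated
- violet: doubling the saturation concentration of gas phase, all else as stated

- at the start none of the gas phase is in solution

1. Slowness comes early in the autumn flask. Target gains 8.1% of the charge in the first 12.0 s, but 0.4 percentage points between 50.0 s and 60.0 s. This is the flask asked about, so I want its level more than its clock.

2. I take the target fraction at the last autumn reading and divide it by the catalyst load, 0.200% of the charge. That gives 80.0, the turnover number: target made per catalyst charged.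

3. If that number held, target would be the number times the load. I test this on the midnight run, whose load is 0.400%. The number predicts 32.0%, but the reading is 20.5%. So midnight reads 51.3 turnovers, fewer than autumn. So the number read at the autumn amount of catalyst does not carry to the midnight amount.

4. The flask asked about is the autumn flask. If its target stays at the last reading, my own reckoning is 16.0% at 2.0 min.

5. The forecast says 16.3%, picks violet, and gives 30% after that change. Its ground is that “the reaction is largely limited by gas supply”.

6. The flask gives 14.3%. Violet is best, adding 15 points against 4.1 points for red and 0.71 points for blue, and it reaches 28.9%. The forecast holds.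

    gas phase ⇌ dissolved gas, rate k1*(csat - [dissolved gas]) (kL = 0.654 s⁻¹)
    starting material + dissolved gas + free catalyst → free catalyst + target (k = 569 M⁻² s⁻¹)
    2 free catalyst → spent catalyst (k = 20.6 M⁻¹ s⁻¹)
    starting material + target → side product (k = 0.0672 M⁻¹ s⁻¹)
    starting material + protic impurity → quenched substrate (k = 0.551 M⁻¹ s⁻¹)

7. At 2.0 min this flask stands at 71.3 turnovers, below the 80.0 of the last autumn reading, and its target is lower than the 16.0% at 1.00 min. Part of the loss is that starting material consumes target: without that step this flask holds 43.4%, not 14.3%. In the neighbour with 1.6 M of starting material, 80.0 turnovers give 4.00%. The computed result is 2.70%, which is 54.0 turnovers.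

The data are calculated with made-up constants; scatter was added.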